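**Retrosynthetic overview**
- Target ⇒ two molecules of a hydroxy-o-quinone by cutting both C3a–C5' bonds (retro double aldol, formal [3+3]); the quinone comes from epicoccine (4,5,6-trihydroxy-7-methyl-1,3-dihydroisobenzofuran) by laccase/O2 oxidation.
- Epicoccine ⇒ its tribenzyl ether (hydrogenolysis) ⇒ the 1,2-bis(hydroxymethyl)arene (cyclodehydration) ⇒ the tris(benzyloxy)methylphthalide (LiAlH4).
- That phthalide ⇒ 4,5,6-trimethoxy-7-methylphthalide (methyl-to-benzyl exchange at the lactone stage) ⇒ 7-bromophthalide + methylboronic acid (Suzuki) ⇒ 4,5,6-trimethoxyphthalide (bromination).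
- 4,5,6-Trimethoxyphthalide ⇒ 3,4,5-trimethoxybenzoic acid + formaldehyde (hydroxymethylation/lactonisation).
- Ring order: benzene ring bought → five-membered oxygen ring (lactone, later cyclic ether) → last step: both arenes become cyclohexenedione rings and the central cyclohexane-1,4-dione ring closes.

Assumption: the SMILES descriptors (R,R in one half, S,S in the other) define the centrosymmetric meso dimer (the natural product dibefurin), which is achiral. Relative configuration is therefore the only stereochemical issue, and all four stereocentres arise together from achiral precursors in the last, enzyme-triggered step.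

Ring positions below use isobenzofuran numbering (C1, O2, C3, C3a, C4–C7, C7a).

**Step 1**
Reactants: 1 3,4,5-trimethoxybenzoic acid; 2 formaldehyde (37% aqueous)
Product: 4 4,5,6-trimethoxyisobenzofuran-1(3H)-one, via hydroxymethyl acid 3 (not isolated)
Conditions: 37% aq. HCHO (3 equiv), conc. HCl, AcOH, 90 °C
Reagents that add atoms: none
Why: Blanc-type electrophilic hydroxymethylation can only occur at the two equivalent positions ortho to the carboxyl group (each ortho/para to methoxy groups), and the benzylic alcohol is trapped at once by the neighbouring acid as the five-membered lactone, which deactivates the ring against a second substitution.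

**Step 2**
Reactants: 4 4,5,6-trimethoxyisobenzofuran-1(3H)-one
Product: 5 7-bromo-4,5,6-trimethoxyisobenzofuran-1(3H)-one
Conditions: NBS (1.1 equiv), TFA (10 mol %), MeCN, 50 °C, dark
Reagents that add atoms: N-bromosuccinimide (NBS), BrN1C(=O)CCC1=O
Why: Electrophilic aromatic bromination is regiochemically unambiguous because C7 is the only ring C–H left and is ortho and para to methoxy groups, while ionic conditions in the dark avoid radical bromination of the lactone CH2.

**Step 3**
Reactants: 5 7-bromo-4,5,6-trimethoxyisobenzofuran-1(3H)-one; 6 methylboronic acid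
Product: 7 4,5,6-trimethoxy-7-methylisobenzofuran-1(3H)-one
Conditions: MeB(OH)2 (3 equiv), Pd(OAc)2 (5 mol %), SPhos (10 mol %), K3PO4 (3 equiv), toluene/H2O (10:1), 100 °C; 1 M HCl work-up
Reagents that add atoms: none
Why: In this Suzuki–Miyaura cross-coupling the ortho lactone carbonyl speeds oxidative addition of zerovalent palladium into the hindered C–Br bond and the bulky, electron-rich SPhos ligand carries the methyl group through transmetalation and reductive elimination at a di-ortho-substituted carbon; any lactone opened by the aqueous base recloses on acidic work-up.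

**Step 4**
Reactants: 7 4,5,6-trimethoxy-7-methylisobenzofuran-1(3H)-one
Product: 8 4,5,6-trihydroxy-7-methylisobenzofuran-1(3H)-one
Conditions: BBr3 (5 equiv), CH2Cl2, −78 °C → 25 °C; then MeOH, H2O
Reagents that add atoms: none
Why: Lewis-acid aryl methyl ether cleavage (BBr3 coordinates each ether oxygen and bromide removes the methyl group by SN2) is done at the robust lactone stage, before any acid-labile benzylic cyclic ether exists.

**Step 5**
Reactants: 8 4,5,6-trihydroxy-7-methylisobenzofuran-1(3H)-one
Product: 9 4,5,6-tris(benzyloxy)-7-methylisobenzofuran-1(3H)-one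
Conditions: BnBr (3.6 equiv), K2CO3 (4.5 equiv), n-Bu4NI (5 mol %), degassed DMF, Ar, 25 → 50 °C
Reagents that add atoms: benzyl bromide (BnBr), BrCc1ccccc1
Why: Williamson ether synthesis on the three phenoxides under oxygen-free conditions installs groups that can be removed at the end under neutral reductive conditions, and the lactone is inert to anhydrous carbonate.

**Step 6**
Reactants: 9 4,5,6-tris(benzyloxy)-7-methylisobenzofuran-1(3H)-one
Product: 10 [3,4,5-tris(benzyloxy)-6-methyl-1,2-phenylene]dimethanol
Conditions: LiAlH4 (1.5 equiv), THF, 0 → 25 °C; H2O, 15% aq. NaOH, H2O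
Reagents that add atoms: none
Why: Hydride reduction of the lactone by LiAlH4 gives the diol cleanly, and aryl benzyl ethers are inert to it.

**Step 7**
Reactants: 10 [3,4,5-tris(benzyloxy)-6-methyl-1,2-phenylene]dimethanol
Product: 11 4,5,6-tris(benzyloxy)-7-methyl-1,3-dihydroisobenzofuran
Conditions: TsOH·H2O (5 mol %), 4 Å molecular sieves, toluene, 60 °C
Reagents that add atoms: none
Why: Acid-catalysed cyclodehydration works because each benzylic alcohol sits para to an alkoxy group, so a stabilised benzylic cation forms easily and is captured by the neighbouring hydroxymethyl group in a 5-exo closure; aryl benzyl ethers tolerate catalytic TsOH and the fully substituted ring excludes Friedel–Crafts side reactions.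

**Step 8**
Reactants: 11 4,5,6-tris(benzyloxy)-7-methyl-1,3-dihydroisobenzofuran
Product: 12 epicoccine (7-methyl-1,3-dihydroisobenzofuran-4,5,6-triol)
Conditions: H2 (1 atm), 10% Pd/C, degassed EtOAc/MeOH (1:1), 25 °C; filter through Celite under Ar, evaporate, use at once
Reagents that add atoms: none
Why: Catalytic hydrogenolysis cleaves aryl benzyl ethers in neutral solvent far faster than the dialkyl benzylic C–O bonds of the dihydroisobenzofuran, and the only by-product is volatile toluene, so the air-sensitive triol is obtained without chromatography.

**Step 9**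
Reactants: 12 epicoccine (two molecules)
Product: 15 dibefurin (target CNP0299498.2; centrosymmetric meso dimer), via hydroxy-o-quinone 13 (not isolated), via mono-aldol adduct 14 (not isolated)
Conditions: laccase (Trametes versicolor), O2 (1 atm) or air, 0.1 M NaOAc buffer pH 5.0/MeCN (9:1), 25 °C; filter the precipitate
Reagents that add atoms: none
Why: Laccase (an oxidoreductase of the multicopper oxidase class) uses O2 to oxidise the pyrogallol to hydroxy-o-quinone 13, whose enol carbon C3a and central ketone C5 pair with a second molecule in a reciprocal double aldol addition (formal [3+3] cyclodimerisation); the antiparallel approach gives a chair cyclohexane-1,4-dione with the two halves on opposite faces and sets all four stereocentres at once (R,R in one half, S,S in the other), and because the aldol steps are reversible and the meso product is sparingly soluble it is the thermodynamic sink, while the fully substituted ring blocks radical C–C coupling and benzotropolone formation.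

**Compound list**
1 | 3,4,5-trimethoxybenzoic acid | COc1cc(cc(OC)c1OC)C(O)=O | starting material
2 | formaldehyde (37% aqueous) | C=O | starting material
3 | 2-(hydroxymethyl)-3,4,5-trimethoxybenzoic acid | COc1cc(C(O)=O)c(CO)c(OC)c1OC | intermediate
4 | 4,5,6-trimethoxyisobenzofuran-1(3H)-one | COc1cc2C(=O)OCc2c(OC)c1OC | intermediate
5 | 7-bromo-4,5,6-trimethoxyisobenzofuran-1(3H)-one | COc1c(Br)c2C(=O)OCc2c(OC)c1OC | intermediate
6 | methylboronic acid | CB(O)O | starting material
7 | 4,5,6-trimethoxy-7-methylisobenzofuran-1(3H)-one | COc1c(C)c2C(=O)OCc2c(OC)c1OC | intermediate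
8 | 4,5,6-trihydroxy-7-methylisobenzofuran-1(3H)-one | Cc1c(O)c(O)c(O)c2COC(=O)c12 | intermediate
9 | 4,5,6-tris(benzyloxy)-7-methylisobenzofuran-1(3H)-one | Cc1c(OCc2ccccc2)c(OCc2ccccc2)c(OCc2ccccc2)c2COC(=O)c12 | intermediate
10 | [3,4,5-tris(benzyloxy)-6-methyl-1,2-phenylene]dimethanol | Cc1c(OCc2ccccc2)c(OCc2ccccc2)c(OCc2ccccc2)c(CO)c1CO | intermediate
11 | 4,5,6-tris(benzyloxy)-7-methyl-1,3-dihydroisobenzofuran | Cc1c(OCc2ccccc2)c(OCc2ccccc2)c(OCc2ccccc2)c2COCc12 | intermediate
12 | epicoccine (7-methyl-1,3-dihydroisobenzofuran-4,5,6-triol) | Cc1c(O)c(O)c(O)c2COCc12 | intermediate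
13 | 4-hydroxy-7-methyl-1,3-dihydroisobenzofuran-5,6-dione (reactive tautomer of the o-quinone) | CC1=C2COCC2=C(O)C(=O)C1=O | intermediate
14 | mono-aldol adduct: 3a-(4,5-dihydroxy-7-methyl-6-oxo-1,3,5,6-tetrahydroisobenzofuran-5-yl)-7-methyl-1,3-dihydroisobenzofuran-4,5,6(3aH)-trione; racemic (R*,R*) at C3a and C5', one enantiomer drawn | CC1=C2COC[C@]2([C@]3(O)C(=O)C(C)=C4COCC4=C3O)C(=O)C(=O)C1=O | intermediate
15 | dibefurin (CNP0299498.2): centrosymmetric meso dimer; the C3a and C5 of one half are bonded to the C5 and C3a of the other; R,R at C3a and C5 of one half, S,S in the other; chair cyclohexane-1,4-dione core | CC1=C2COC[C@]23C(=O)[C@](O)(C1=O)[C@@]12COCC1=C(C)C(=O)[C@]3(O)C2=O | target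

**Step count and risks**
Total step count: 9. Longest linear sequence: 9 steps (1 → 15).

Steps most likely to fail:

- **Step 9 (laccase oxidation and dimerisation).** The enzyme may be inhibited by cosolvent or precipitating product, or phenoxyl radicals may give oligomers. The fallback sets out from 12 and comes back at 15. It separates oxidation from C–C bond formation and uses no enzyme: 12 is oxidised with Ag2O in dry, degassed Et2O/MeCN at 0 °C to a solution of quinone 13, the silver is filtered off, and the filtrate is stirred with NaOAc/AcOH buffer, which triggers the double aldol and lets 15 crystallise. No compound outside the list is made (entry F0).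

- **Step 8 (hydrogenolysis to air-sensitive epicoccine).** The dihydrofuran C–O bonds may be over-reduced, or the triol may oxidise during handling. The fallback sets out from 7 and comes back at 12. It keeps the methyl ethers and drops the benzyl groups altogether. LiAlH4 in THF reduces 7 to (3,4,5-trimethoxy-6-methyl-1,2-phenylene)dimethanol F1. Catalytic TsOH in toluene closes it to 4,5,6-trimethoxy-7-methyl-1,3-dihydroisobenzofuran F2. BBr3 in CH2Cl2 (−78 → 0 °C) followed by a degassed aqueous NaHCO3 quench removes the three methyl groups to give 12. Any cyclic ether opened by BBr3 to an o-(bromomethyl)benzyl borate should reclose during the aqueous quench by 5-exo displacement.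

- **Step 3 (Suzuki methylation of a di-ortho-substituted bromide).** Protodebromination or slow transmetalation of the methyl group may lower the yield. The fallback sets out from 4 and comes back at 7. It builds the methyl group by electrophilic formylation and deoxygenation instead of cross-coupling. Rieche formylation (Cl2CHOMe, TiCl4, CH2Cl2, 0 °C) at the only free ring position gives 5,6,7-trimethoxy-3-oxo-1,3-dihydroisobenzofuran-4-carbaldehyde F3 (the 7-formyl derivative of 4). Ionic hydrogenation (Et3SiH, TFA, CH2Cl2, 0 → 25 °C) then reduces the electron-rich aryl aldehyde to the methyl group of 7.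

**Further compounds**
F0 | step 9 | none | none
F1 | step 8 | (3,4,5-trimethoxy-6-methyl-1,2-phenylene)dimethanol | COc1c(C)c(CO)c(CO)c(OC)c1OC
F2 | step 8 | 4,5,6-trimethoxy-7-methyl-1,3-dihydroisobenzofuran | COc1c(C)c2COCc2c(OC)c1OC
F3 | step 3 | 5,6,7-trimethoxy-3-oxo-1,3-dihydroisobenzofuran-4-carbaldehyde | COc1c(C=O)c2C(=O)OCc2c(OC)c1OC
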